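**Strategy**

Labdane numbering is used. Everything rests on opening ring B of the trans-decalin at C5–C10 and C8–C9: the C9–C10 edge becomes an (E)-β-methyl enoate dienophile and C5–C8 a 1-silyloxy diene, joined through C1–C4 of ring A, which carry the C2 oxygen and the C4 gem-dimethyl group. One intramolecular Diels–Alder reaction of this acyclic triene closes rings A and B together and sets C5, C9 and C10 from the single C2 stereocentre, itself made by an asymmetric vinylogous aldol reaction. The C8 oxygen later becomes the exocyclic methylene; the C11 ester is extended by one carbon and the (Z)-acetoxy acid chain is added by anti-carbomagnesiation of propargyl alcohol.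

Key step: step 6

Remark: locants C1–C20 in the text follow labdane numbering; for step 3 it is assumed that the chosen antipode of the chiral Lewis base directs attack to the Si face of aldehyde 3 (giving 5R), the other antipode being taken if the sense proves opposite.

**Route**

Step 1
Reactants: 1 2,2-dimethylpent-4-enal
Product: 3 3,3-dimethylhex-5-enal, via enol ether 2 (not isolated)
Conditions: Ph3P(CH2OMe)Cl, KOt-Bu, THF, 0 °C; then 2 M HCl, THF, rt
Reagents that add atoms: (methoxymethyl)triphenylphosphonium chloride COC[P+](c1ccccc1)(c1ccccc1)c1ccccc1.[Cl-]; water O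
Why: Wittig methoxymethylenation of the non-enolisable aldehyde followed by acid hydrolysis of the enol ether should give the one-carbon homologue, with no stereocentre involved.

Step 2
Reactants: 4 methyl 3-methylbut-2-enoate
Product: 5 tert-butyl[(1-methoxy-3-methylbuta-1,3-dien-1-yl)oxy]dimethylsilane
Conditions: LiN(i-Pr)2, THF/DMPU, −78 °C; then t-BuMe2SiCl, −78 °C → rt
Reagents that add atoms: tert-butyldimethylsilyl chloride CC(C)(C)[Si](C)(C)Cl
Why: γ-Deprotonation of the enoate and O-silylation of the extended enolate should give the silyl dienol ether needed for a vinylogous Mukaiyama aldol reaction.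

Step 3
Reactants: 3 3,3-dimethylhex-5-enal; 5 silyl dienol ether
Product: 6 methyl (2E,5R)-5-hydroxy-3,7,7-trimethyldeca-2,9-dienoate
Conditions: SiCl4 (1.1 equiv), chiral 1,1'-binaphthyl-2,2'-diamine-derived bis(phosphoramide) (5 mol %), i-Pr2NEt (10 mol %), CH2Cl2, −78 °C; aq. NaHCO3
Reagents that add atoms: none
Why: In this catalytic enantioselective vinylogous Mukaiyama aldol reaction the chiral Lewis base–SiCl4 complex activates the aldehyde, the dienolate attacks through its γ-carbon on the Si face to set C2 (5R in 6), and the extended dienolate should deliver the E enoate with the methyl group cis to the ester.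

Step 4
Reactants: 6 hydroxy enoate
Product: 7 methyl (2E,5R)-5-[(tert-butyldimethylsilyl)oxy]-3,7,7-trimethyldeca-2,9-dienoate
Conditions: t-BuMe2SiCl, imidazole, DMF, rt
Reagents that add atoms: tert-butyldimethylsilyl chloride CC(C)(C)[Si](C)(C)Cl
Why: Standard silylation of the secondary alcohol should give an ether that lasts until the final step.

Step 5
Reactants: 7 silyl ether
Product: 8 methyl (2E,5R,9E)-5-[(tert-butyldimethylsilyl)oxy]-3,7,7-trimethyl-11-oxoundeca-2,9-dienoate
Conditions: crotonaldehyde (5 equiv), second-generation Grubbs catalyst (3 mol %), CH2Cl2, 40 °C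
Reagents that add atoms: (E)-but-2-enal C/C=C/C=O
Why: Olefin cross-metathesis of the terminal alkene with the electron-poor partner should give the E enal, the trisubstituted enoate being inert to the catalyst.

Step 6
Reactants: 8 enal enoate
Product: 10 methyl (1S,2R,4aR,7R,8aR)-7-[(tert-butyldimethylsilyl)oxy]-5,5,8a-trimethyl-2-[(triethylsilyl)oxy]-1,2,4a,5,6,7,8,8a-octahydronaphthalene-1-carboxylate, via silyl dienol ether 9 (not isolated)
Conditions: Et3SiOTf (1.3 equiv), Et3N (2 equiv), toluene, 0 °C → rt; filter (Celite, pentane); then toluene (0.01 M), BHT, 150 °C, sealed tube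
Reagents that add atoms: triethylsilyl trifluoromethanesulfonate CC[Si](CC)(CC)OS(=O)(=O)C(F)(F)F
Why: Soft enolisation of the enal at C5 gives the (5E,7E)-1-silyloxy diene 9, which on heating should undergo a concerted, asynchronous type 1 intramolecular Diels–Alder reaction with the (E)-enoate, the C5–C10 bond running ahead of C8–C9 because the diene HOMO is largest at C5 and the enoate LUMO at C10. The closest known reaction type is the cycloaddition of silyl dienol ethers, made in situ from enals or enones with a silyl triflate and Et3N, onto tethered enoates. Ring B closes as the cyclohexene of the [4+2] through both new bonds, ring A as the six-membered tether ring through C5–C10 alone, fused, in a chair-like array. The cis relation of the C10 methyl and the C9 ester follows from the E geometry of the enoate in a suprafacial addition, the trans ring fusion (C5–H anti to C10–CH3) from the transition state with the ester endo, and the C8 silyloxy group, cis to the ester, from the E enol ether; this last centre is erased in step 11. The absolute sense comes from C2, whose silyloxy group sits equatorial on the chair-like tether, since the other diene face would force it 1,3-diaxial to the C10 methyl and the axial C4 methyl. The step needs endo (trans-fusion) and facial selectivity, which the terminal ester on an E dienophile, the leading C5–C10 bond, residual silyl triflate as a mild Lewis acid and the gem-dimethyl group in the tether should secure.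

Step 7
Reactants: 10 Diels–Alder adduct
Product: 11 methyl (1S,2R,4aR,7R,8aR)-7-[(tert-butyldimethylsilyl)oxy]-5,5,8a-trimethyl-2-[(triethylsilyl)oxy]decahydronaphthalene-1-carboxylate
Conditions: H2 (1 atm), 5% Pt/C, EtOAc, rt
Reagents that add atoms: none
Why: Heterogeneous hydrogenation should saturate the only C=C bond (C6=C7) without creating a stereocentre and without hydrogenolysis of the allylic silyl ether on platinum.

Step 8
Reactants: 11 saturated ester
Product: 12 (1S,2R,4aR,7R,8aR)-7-[(tert-butyldimethylsilyl)oxy]-5,5,8a-trimethyl-2-[(triethylsilyl)oxy]decahydronaphthalene-1-carbaldehyde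
Conditions: i-Bu2AlH (1.2 equiv), CH2Cl2, −78 °C; MeOH, then aq. KNa tartrate
Reagents that add atoms: none
Why: Partial reduction of the hindered methyl ester should stop at the aldehyde because the tetrahedral aluminium acetal survives at −78 °C until work-up.

Step 9
Reactants: 12 aldehyde
Product: 13 tert-butyl{[(2R,4aR,7R,8S,8aR)-8-ethenyl-4,4,8a-trimethyl-7-[(triethylsilyl)oxy]decahydronaphthalen-2-yl]oxy}dimethylsilane
Conditions: Ph3PCH3Br, KOt-Bu, THF, 0 °C
Reagents that add atoms: methyltriphenylphosphonium bromide C[P+](c1ccccc1)(c1ccccc1)c1ccccc1.[Br-]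
Why: Wittig methylenation of the aldehyde adds C12, and C9 should keep its equatorial, thermodynamically favoured substituent.

Step 10
Reactants: 13 vinyl bis(silyl ether)
Product: 14 (1S,2R,4aR,7R,8aR)-7-[(tert-butyldimethylsilyl)oxy]-1-ethenyl-5,5,8a-trimethyldecahydronaphthalen-2-ol
Conditions: PPTS (0.2 equiv), MeOH/CH2Cl2, 0 °C → rt
Reagents that add atoms: none
Why: Acid-catalysed methanolysis should remove the triethylsilyl ether far faster than the tert-butyldimethylsilyl ether.

Step 11
Reactants: 14 secondary alcohol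
Product: 15 (1S,4aR,7R,8aR)-7-[(tert-butyldimethylsilyl)oxy]-1-ethenyl-5,5,8a-trimethyloctahydronaphthalen-2(1H)-one
Conditions: Dess–Martin periodinane, NaHCO3, CH2Cl2, 0 °C → rt
Reagents that add atoms: none
Why: Dess–Martin oxidation in a buffered, neutral medium should give the C8 ketone without moving the β,γ-double bond into conjugation or epimerising C9, whose side chain is equatorial.

Step 12
Reactants: 15 ketone
Product: 16 tert-butyl{[(2R,4aR,8R,8aR)-8-ethenyl-4,4,8a-trimethyl-7-methylidenedecahydronaphthalen-2-yl]oxy}dimethylsilane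
Conditions: Zn, CH2Br2, TiCl4, THF/CH2Cl2, 0 °C → rt
Reagents that add atoms: dibromomethane BrCBr
Why: Takai–Lombardo methylenation, a non-basic zinc–titanium carbenoid olefination, should convert the hindered, easily enolised ketone into the exocyclic alkene without enolate chemistry at C9.

Step 13
Reactants: 16 diene
Product: 18 {[(2R,4aR,8R,8aR)-8-(2-bromoethyl)-4,4,8a-trimethyl-7-methylidenedecahydronaphthalen-2-yl]oxy}(tert-butyl)dimethylsilane, via alkylzirconocene chloride 17 (not isolated)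
Conditions: Cp2Zr(H)Cl (1.2 equiv), THF, rt; then NBS, 0 °C
Reagents that add atoms: N-bromosuccinimide O=C1CCC(=O)N1Br
Why: Hydrozirconation is highly sensitive to substitution, so Cp2Zr(H)Cl should add only to the monosubstituted vinyl group with zirconium on the terminal carbon C12, and bromination of the C–Zr bond gives the primary bromide.

Step 14
Reactants: 18 bromide
Product: 22 (2Z)-3-[(acetyloxy)methyl]-5-[(1R,4aR,7R,8aR)-7-[(tert-butyldimethylsilyl)oxy]-5,5,8a-trimethyl-2-methylidenedecahydronaphthalen-1-yl]pent-2-enoic acid, via Grignard reagent 19 (not isolated), via vinylmagnesium chelate 20 (not isolated), via magnesium carboxylate 21 (not isolated)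
Conditions: Mg, THF, 45 °C; added to HC≡CCH2OMgCl (1.5 equiv, from propargyl alcohol and i-PrMgCl, −20 °C), CuI (15 mol %), THF/Et2O, −20 °C → rt; CO2, −30 → 0 °C; Ac2O (6 equiv), 0 °C; cold 1 M HCl
Reagents that add atoms: prop-2-yn-1-ol C#CCO; carbon dioxide O=C=O; acetic anhydride CC(=O)OC(C)=O
Why: Copper-catalysed anti-carbomagnesiation of the propargyl alkoxide puts C12 on the internal alkyne carbon and magnesium on the terminal one, held cis to C16 in a five-membered oxamagnesacycle, so that carboxylation with retention and in situ O-acetylation of the alkoxide should give the acid with C15 cis to C16 (2Z) without a free hydroxy acid ever being present.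

Step 15
Reactants: 22 silyl-protected acid
Product: 23 (2Z)-3-[(acetyloxy)methyl]-5-[(1R,4aR,7R,8aR)-7-hydroxy-5,5,8a-trimethyl-2-methylidenedecahydronaphthalen-1-yl]pent-2-enoic acid
Conditions: HF·pyridine, pyridine, THF, 0 °C → rt
Reagents that add atoms: none
Why: Fluoride cleavage of the silyl ether under mildly acidic conditions should leave the allylic acetate, the acid and the exocyclic alkene untouched.

**Compound list**

1 | 2,2-dimethylpent-4-enal | C=CCC(C)(C)C=O | starting material
2 | 1-methoxy-3,3-dimethylhexa-1,5-diene (E/Z mixture) | C=CCC(C)(C)C=COC | intermediate (not isolated)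
3 | 3,3-dimethylhex-5-enal | C=CCC(C)(C)CC=O | intermediate
4 | methyl 3-methylbut-2-enoate | COC(=O)C=C(C)C | starting material
5 | tert-butyl[(1-methoxy-3-methylbuta-1,3-dien-1-yl)oxy]dimethylsilane | C=C(C)C=C(OC)O[Si](C)(C)C(C)(C)C | intermediate
6 | methyl (2E,5R)-5-hydroxy-3,7,7-trimethyldeca-2,9-dienoate | COC(=O)/C=C(\C)C[C@H](O)CC(C)(C)CC=C | intermediate
7 | methyl (2E,5R)-5-[(tert-butyldimethylsilyl)oxy]-3,7,7-trimethyldeca-2,9-dienoate | COC(=O)/C=C(\C)C[C@H](O[Si](C)(C)C(C)(C)C)CC(C)(C)CC=C | intermediate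
8 | methyl (2E,5R,9E)-5-[(tert-butyldimethylsilyl)oxy]-3,7,7-trimethyl-11-oxoundeca-2,9-dienoate | COC(=O)/C=C(\C)C[C@H](O[Si](C)(C)C(C)(C)C)CC(C)(C)C/C=C/C=O | intermediate
9 | methyl (2E,5S,8E,10E)-5-[(tert-butyldimethylsilyl)oxy]-3,7,7-trimethyl-11-[(triethylsilyl)oxy]undeca-2,8,10-trienoate (same spatial arrangement at C5 as in 8) | COC(=O)/C=C(\C)C[C@H](O[Si](C)(C)C(C)(C)C)CC(C)(C)/C=C/C=C/O[Si](CC)(CC)CC | intermediate (not isolated)
10 | methyl (1S,2R,4aR,7R,8aR)-7-[(tert-butyldimethylsilyl)oxy]-5,5,8a-trimethyl-2-[(triethylsilyl)oxy]-1,2,4a,5,6,7,8,8a-octahydronaphthalene-1-carboxylate | CC[Si](CC)(CC)O[C@@H]1C=C[C@@H]2C(C)(C)C[C@@H](O[Si](C)(C)C(C)(C)C)C[C@@]2(C)[C@@H]1C(=O)OC | intermediate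
11 | methyl (1S,2R,4aR,7R,8aR)-7-[(tert-butyldimethylsilyl)oxy]-5,5,8a-trimethyl-2-[(triethylsilyl)oxy]decahydronaphthalene-1-carboxylate | CC[Si](CC)(CC)O[C@@H]1CC[C@@H]2C(C)(C)C[C@@H](O[Si](C)(C)C(C)(C)C)C[C@@]2(C)[C@@H]1C(=O)OC | intermediate
12 | (1S,2R,4aR,7R,8aR)-7-[(tert-butyldimethylsilyl)oxy]-5,5,8a-trimethyl-2-[(triethylsilyl)oxy]decahydronaphthalene-1-carbaldehyde | CC[Si](CC)(CC)O[C@@H]1CC[C@@H]2C(C)(C)C[C@@H](O[Si](C)(C)C(C)(C)C)C[C@@]2(C)[C@@H]1C=O | intermediate
13 | tert-butyl{[(2R,4aR,7R,8S,8aR)-8-ethenyl-4,4,8a-trimethyl-7-[(triethylsilyl)oxy]decahydronaphthalen-2-yl]oxy}dimethylsilane | CC[Si](CC)(CC)O[C@@H]1CC[C@@H]2C(C)(C)C[C@@H](O[Si](C)(C)C(C)(C)C)C[C@@]2(C)[C@@H]1C=C | intermediate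
14 | (1S,2R,4aR,7R,8aR)-7-[(tert-butyldimethylsilyl)oxy]-1-ethenyl-5,5,8a-trimethyldecahydronaphthalen-2-ol | O[C@@H]1CC[C@@H]2C(C)(C)C[C@@H](O[Si](C)(C)C(C)(C)C)C[C@@]2(C)[C@@H]1C=C | intermediate
15 | (1S,4aR,7R,8aR)-7-[(tert-butyldimethylsilyl)oxy]-1-ethenyl-5,5,8a-trimethyloctahydronaphthalen-2(1H)-one | O=C1CC[C@@H]2C(C)(C)C[C@@H](O[Si](C)(C)C(C)(C)C)C[C@@]2(C)[C@@H]1C=C | intermediate
16 | tert-butyl{[(2R,4aR,8R,8aR)-8-ethenyl-4,4,8a-trimethyl-7-methylidenedecahydronaphthalen-2-yl]oxy}dimethylsilane | C=C1CC[C@@H]2C(C)(C)C[C@@H](O[Si](C)(C)C(C)(C)C)C[C@@]2(C)[C@@H]1C=C | intermediate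
17 | chlorobis(cyclopentadienyl)zirconium alkyl formed at C12 of 16 | C=C1CC[C@@H]2C(C)(C)C[C@@H](O[Si](C)(C)C(C)(C)C)C[C@@]2(C)[C@@H]1CC[Zr](Cl)(C1C=CC=C1)C1C=CC=C1 | intermediate (not isolated)
18 | {[(2R,4aR,8R,8aR)-8-(2-bromoethyl)-4,4,8a-trimethyl-7-methylidenedecahydronaphthalen-2-yl]oxy}(tert-butyl)dimethylsilane | C=C1CC[C@@H]2C(C)(C)C[C@@H](O[Si](C)(C)C(C)(C)C)C[C@@]2(C)[C@@H]1CCBr | intermediate
19 | bromomagnesium alkyl (Grignard reagent) of 18 | C=C1CC[C@@H]2C(C)(C)C[C@@H](O[Si](C)(C)C(C)(C)C)C[C@@]2(C)[C@@H]1CC[Mg]Br | intermediate (not isolated)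
20 | 2,5-dihydro-1,2-oxamagnesole chelate carrying the C11–C12 chain at its 4-position | C=C1CC[C@@H]2C(C)(C)C[C@@H](O[Si](C)(C)C(C)(C)C)C[C@@]2(C)[C@@H]1CCC1=C[Mg]OC1 | intermediate (not isolated)
21 | cyclic magnesium (Z)-carboxylate alkoxide | C=C1CC[C@@H]2C(C)(C)C[C@@H](O[Si](C)(C)C(C)(C)C)C[C@@]2(C)[C@@H]1CCC1=CC(=O)O[Mg]OC1 | intermediate (not isolated)
22 | (2Z)-3-[(acetyloxy)methyl]-5-[(1R,4aR,7R,8aR)-7-[(tert-butyldimethylsilyl)oxy]-5,5,8a-trimethyl-2-methylidenedecahydronaphthalen-1-yl]pent-2-enoic acid | C=C1CC[C@@H]2C(C)(C)C[C@@H](O[Si](C)(C)C(C)(C)C)C[C@@]2(C)[C@@H]1CC/C(=C/C(=O)O)COC(C)=O | intermediate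
23 | (2Z)-3-[(acetyloxy)methyl]-5-[(1R,4aR,7R,8aR)-7-hydroxy-5,5,8a-trimethyl-2-methylidenedecahydronaphthalen-1-yl]pent-2-enoic acid | C=C1CC[C@@H]2C(C)(C)C[C@@H](O)C[C@@]2(C)[C@@H]1CC/C(=C/C(=O)O)COC(C)=O | target

**Count and risks**

Total step count: 15. Longest linear sequence: 14 steps (steps 1 and 3–15; step 2 prepares the second fragment).

The three steps most likely to fail:

1. Step 6. The exo transition state may compete and give cis-fused material, the enol ether may form partly with Z geometry and then not cyclise, or the dienol ether may be cleaved on heating. The fallback is a Lewis-acid-promoted cycloaddition of an acid-tolerant dienyl ester. It sets out from 8: enol acetylation (Ac2O, Et3N, DMAP, 60 °C) gives methyl (2E,5S,8E,10E)-11-(acetyloxy)-5-[(tert-butyldimethylsilyl)oxy]-3,7,7-trimethylundeca-2,8,10-trienoate F1. Et2AlCl (2.2 equiv, CH2Cl2, −78 → −20 °C) activates the enoate so that the ester-endo, trans-fused mode should dominate, giving methyl (1S,2R,4aR,7R,8aR)-2-(acetyloxy)-7-[(tert-butyldimethylsilyl)oxy]-5,5,8a-trimethyl-1,2,4a,5,6,7,8,8a-octahydronaphthalene-1-carboxylate F2. Hydrogenation (H2, Pt/C) gives methyl (1S,2R,4aR,7R,8aR)-2-(acetyloxy)-7-[(tert-butyldimethylsilyl)oxy]-5,5,8a-trimethyldecahydronaphthalene-1-carboxylate F3, and excess i-Bu2AlH reduces both esters to (1R,2R,4aR,7R,8aR)-7-[(tert-butyldimethylsilyl)oxy]-1-(hydroxymethyl)-5,5,8a-trimethyldecahydronaphthalen-2-ol F4. Et3SiOTf and 2,6-lutidine give tert-butyldimethyl({(2R,4aR,7R,8R,8aR)-4,4,8a-trimethyl-7-[(triethylsilyl)oxy]-8-{[(triethylsilyl)oxy]methyl}decahydronaphthalen-2-yl}oxy)silane F5. Swern oxidation, which converts a primary triethylsilyl ether directly into the aldehyde and spares the secondary one, brings the route back at 12.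

2. Step 14. The Grignard reagent may be protonated by the acetylenic C–H of the excess alkoxide, carboxylation may be incomplete, or the mixed anhydride formed from the carboxylate and Ac2O may be attacked by still-free alkoxide and close the butenolide. The fallback separates trapping, acetylation and carboxyl introduction. It sets out from 18: the same Grignard reagent 19 and carbomagnesiation, but chelate 20 is quenched with I2 to give (2Z)-2-{2-[(1R,4aR,7R,8aR)-7-[(tert-butyldimethylsilyl)oxy]-5,5,8a-trimethyl-2-methylidenedecahydronaphthalen-1-yl]ethyl}-3-iodoprop-2-en-1-ol F6. Ac2O and pyridine give (2Z)-2-{2-[(1R,4aR,7R,8aR)-7-[(tert-butyldimethylsilyl)oxy]-5,5,8a-trimethyl-2-methylidenedecahydronaphthalen-1-yl]ethyl}-3-iodoprop-2-en-1-yl acetate F7. Palladium-catalysed hydroxycarbonylation (Pd(OAc)2, PPh3, CO 1 atm, H2O, Et3N, DMF, 50 °C) proceeds with retention of alkene geometry and returns the route at 22.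

3. Step 3. Turnover may be slow with an enolisable aliphatic aldehyde, and an uncatalysed background reaction may erode the enantiomeric purity on which every later stereocentre depends. The fallback sets C2 by kinetic resolution of an epoxide and builds the enoate by carbometalation. It sets out from 3: Corey–Chaykovsky epoxidation (Me3SI, KOt-Bu, DMSO/THF) gives racemic 2-(2,2-dimethylpent-4-en-1-yl)oxirane F8. Hydrolytic kinetic resolution with the (salen)Co(OAc) antipode that consumes the S epoxide (0.55 equiv H2O) leaves (2R)-2-(2,2-dimethylpent-4-en-1-yl)oxirane F9. Opening at the terminal carbon with LiC≡CH·H2NCH2CH2NH2 in DMSO gives (4R)-6,6-dimethylnon-8-en-1-yn-4-ol F10, and silylation (t-BuMe2SiCl, imidazole) gives tert-butyl{[(4R)-6,6-dimethylnon-8-en-1-yn-4-yl]oxy}dimethylsilane F11. Negishi syn-carboalumination of the terminal alkyne (Me3Al, Cp2ZrCl2 cat., CH2Cl2) with a ClCO2Me quench places methyl and ester cis and returns the route at 7.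

**Further compounds**

F1 | step 6 | methyl (2E,5S,8E,10E)-11-(acetyloxy)-5-[(tert-butyldimethylsilyl)oxy]-3,7,7-trimethylundeca-2,8,10-trienoate | COC(=O)/C=C(\C)C[C@H](O[Si](C)(C)C(C)(C)C)CC(C)(C)/C=C/C=C/OC(C)=O
F2 | step 6 | methyl (1S,2R,4aR,7R,8aR)-2-(acetyloxy)-7-[(tert-butyldimethylsilyl)oxy]-5,5,8a-trimethyl-1,2,4a,5,6,7,8,8a-octahydronaphthalene-1-carboxylate | CC(=O)O[C@@H]1C=C[C@@H]2C(C)(C)C[C@@H](O[Si](C)(C)C(C)(C)C)C[C@@]2(C)[C@@H]1C(=O)OC
F3 | step 6 | methyl (1S,2R,4aR,7R,8aR)-2-(acetyloxy)-7-[(tert-butyldimethylsilyl)oxy]-5,5,8a-trimethyldecahydronaphthalene-1-carboxylate | CC(=O)O[C@@H]1CC[C@@H]2C(C)(C)C[C@@H](O[Si](C)(C)C(C)(C)C)C[C@@]2(C)[C@@H]1C(=O)OC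
F4 | step 6 | (1R,2R,4aR,7R,8aR)-7-[(tert-butyldimethylsilyl)oxy]-1-(hydroxymethyl)-5,5,8a-trimethyldecahydronaphthalen-2-ol | O[C@@H]1CC[C@@H]2C(C)(C)C[C@@H](O[Si](C)(C)C(C)(C)C)C[C@@]2(C)[C@@H]1CO
F5 | step 6 | tert-butyldimethyl({(2R,4aR,7R,8R,8aR)-4,4,8a-trimethyl-7-[(triethylsilyl)oxy]-8-{[(triethylsilyl)oxy]methyl}decahydronaphthalen-2-yl}oxy)silane | CC[Si](CC)(CC)O[C@@H]1CC[C@@H]2C(C)(C)C[C@@H](O[Si](C)(C)C(C)(C)C)C[C@@]2(C)[C@@H]1CO[Si](CC)(CC)CC
F6 | step 14 | (2Z)-2-{2-[(1R,4aR,7R,8aR)-7-[(tert-butyldimethylsilyl)oxy]-5,5,8a-trimethyl-2-methylidenedecahydronaphthalen-1-yl]ethyl}-3-iodoprop-2-en-1-ol | C=C1CC[C@@H]2C(C)(C)C[C@@H](O[Si](C)(C)C(C)(C)C)C[C@@]2(C)[C@@H]1CC/C(=C/I)CO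
F7 | step 14 | (2Z)-2-{2-[(1R,4aR,7R,8aR)-7-[(tert-butyldimethylsilyl)oxy]-5,5,8a-trimethyl-2-methylidenedecahydronaphthalen-1-yl]ethyl}-3-iodoprop-2-en-1-yl acetate | C=C1CC[C@@H]2C(C)(C)C[C@@H](O[Si](C)(C)C(C)(C)C)C[C@@]2(C)[C@@H]1CC/C(=C/I)COC(C)=O
F8 | step 3 | racemic 2-(2,2-dimethylpent-4-en-1-yl)oxirane | C=CCC(C)(C)CC1CO1
F9 | step 3 | (2R)-2-(2,2-dimethylpent-4-en-1-yl)oxirane | C=CCC(C)(C)C[C@@H]1CO1
F10 | step 3 | (4R)-6,6-dimethylnon-8-en-1-yn-4-ol | C#CC[C@H](O)CC(C)(C)CC=C
F11 | step 3 | tert-butyl{[(4R)-6,6-dimethylnon-8-en-1-yn-4-yl]oxy}dimethylsilane | C#CC[C@H](O[Si](C)(C)C(C)(C)C)CC(C)(C)CC=C
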